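Thursday's run, at 2 mol% catalyst, still lacks 3.10 % of its product at 40.0 min. Monday's run, at 3.1 mol%, lacks 0.400 % at the same time. The two runs differ in loading, and the new flask has less catalyst than either.

| setting | Thursday's | Monday's | flask |
|---|---|---|---|
| starting material | 0.27 M | 0.27 M | 0.27 M |
| coupling partner | 1.1 equiv | 1.1 equiv | 1.10 equiv |
| free catalyst | 2 mol% | 3.1 mol% | 1.4 mol% |
| remark | run made earlier | run made earlier |  |
| time |  |  | 1.0 h |

| run | time / min | product / % |
|---|---|---|
| Thursday's | 6.00 | 31.2 |
| Thursday's | 12.0 | 54.8 |
| Thursday's | 20.0 | 76.0 |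
| Thursday's | 25.0 | 85.4 |
| Thursday's | 30.0 | 92.2 |
| Thursday's | 40.0 | 96.9 |
| Monday's | 6.00 | 44.9 |
| Monday's | 12.0 | 72.3 |
| Monday's | 20.0 | 91.9 |
| Monday's | 25.0 | 97.4 |
| Monday's | 30.0 | 99.3 |
| Monday's | 40.0 | 99.6 |

(each reading ± 0.5 percentage points)

* amount of product in percent of the starting material charged, at 12 min, 30 min and 1.0 h

I carry one number. The flask's loading over Thursday's is 0.700. This factor, the catalyst clock, turns a flask's minutes into Thursday minutes. My rule, with starting material at 0.27 M and coupling partner at 1.10 equiv held fixed, is that equal Thursday minutes give equal product. Monday's clock is 1.55, so I can test the rule. Monday's 12.0 min count as 18.6 min on Thursday's clock. Straight interpolation in Thursday's curve gives 72.3 % there, and Monday reads 72.3 %. The gap is smaller than the scatter of a reading.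

Now I build the flask up. First I take the main step alone, at a constant pace. Thursday's opening 6.00 min give 31.2 %, so the flask's clock gives 3.64 % min⁻¹. That means 43.7 % at 12 min, but 109 % at 30 min, more than was charged.

Next I add the running down of starting material, by reading Thursday's curve itself. The flask's 12 min count as 8.40 min on Thursday's clock, and straight interpolation gives 40.6 %. Its 30 min are 21.0 min, which gives 77.9 %.

The tail comes last. On the clock, the flask's 1.0 h lies past Thursday's last reading, so I use Monday's curve at 27.1 min of Monday's time. That gives 98.2 %.

The forecast gives 40.6 %, 78.7 % and 97.6 %, holding the reaction “first order in catalyst with no threshold”. It stands above my reckoning at 30 min and below it at 1.0 h.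

The flask gives 41.9 %, 78.5 % and 98.1 %.

    coupling partner + free catalyst → catalyst intermediate A (k = 0.813 L mol⁻¹ s⁻¹)
    starting material + catalyst intermediate A → catalyst intermediate B (k = 0.508 L mol⁻¹ s⁻¹)
    catalyst intermediate B ⇌ released group + catalyst intermediate C (K = 0.210 M, k = 0.384 s⁻¹)
    catalyst intermediate C → free catalyst + product (k = 0.197 s⁻¹)

The clock of 0.700 puts the flask's 78.5 % at 21.0 min, beside Thursday's 76.0 % at 20.0 min, and Monday's 72.3 % stands at 18.6 min on the same clock. At 1.00 h in the flask, coupling partner takes up each free catalyst 9.18 times faster than starting material uses each catalyst intermediate A. The flask then holds 86.7 % of its catalyst as catalyst intermediate A, the resting state, against free catalyst at 10.1 %.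

All runs stem from a simulated flask on assumed constants; the scatter is artificial.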